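**Retrosynthetic overview**

1. Target 18 ⇐ 16: the two aryl benzyl ethers and the carbinol silyl ether come off last, and the 3,4-trans relationship is set just before by base equilibration at C3 (lactone locants: O1, C2 = carbonyl, C3 carries the benzyl group, C4 the carbinol side chain, C5 = ring CH2).
2. Lactone (the only ring the route has to build) ⇐ styrenyl chloride 13 + formate: O1–C5 and C2–C3 are made together, the whole C2(=O)–O1 unit arriving as CO2•− spliced between the styrene β-carbon and the CH2Cl carbon (formal [3+2] annulation, closed 5-exo-tet).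
3. 13 ⇐ Evans syn-aldol of styrylacetyl imide 7 with aldehyde 1 (sets C4 and the carbinol carbon), then silylation, reductive removal of the auxiliary and Appel chlorination.
4. 7 ⇐ acid 4 ⇐ Wittig reaction of the same aldehyde 1, so both guaiacyl rings come from O-benzylvanillin.
5. Enabling feature: C2 is a carboxyl carbon between ring O1 and C3; C3 is homobenzylic to the guaiacyl ring of the 3-benzyl group, so it can be the β-carbon of a styrene (radical addition there leaves a benzylic radical); C5 is an unsubstituted CH2 in 1,3-relation to C3, so it can be a primary alkyl chloride.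

Key step: step 7

Remark: the geometry of the Wittig alkene is immaterial to the target, because that double bond is saturated in step 7; the E isomer is written throughout.

**Step 1**
Reactants: 1 4-(benzyloxy)-3-methoxybenzaldehyde; 2 (2-carboxyethyl)triphenylphosphonium bromide
Product: 4 (E)-4-[4-(benzyloxy)-3-methoxyphenyl]but-3-enoic acid, via ylide carboxylate 3 (not isolated)
Conditions: NaN(SiMe3)2 (2.1 equiv), THF, 0 °C; then 1, −78 °C → rt; aq. HCl
Reagents that add atoms: none
Why: Wittig olefination with the carboxylate-bearing ylide should give the β,γ-unsaturated acid, in which the styrene-conjugated position of the double bond is the stable one; no stereocentre is formed.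

**Step 2**
Reactants: 4 (E)-4-[4-(benzyloxy)-3-methoxyphenyl]but-3-enoic acid; 5 (S)-4-benzyloxazolidin-2-one
Product: 7 (S)-4-benzyl-3-{(E)-4-[4-(benzyloxy)-3-methoxyphenyl]but-3-enoyl}oxazolidin-2-one, via mixed pivalic anhydride 6 (not isolated)
Conditions: t-BuCOCl, Et3N, THF, −20 °C; then 5, LiCl, −20 °C → rt
Reagents that add atoms: none
Why: N-acylation of the oxazolidinone through the mixed pivalic anhydride under LiCl/Et3N activation is mild enough not to enolise the styrylacetyl unit; no stereocentre is formed.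

**Step 3**
Reactants: 7 (S)-4-benzyl-3-{(E)-4-[4-(benzyloxy)-3-methoxyphenyl]but-3-enoyl}oxazolidin-2-one; 1 4-(benzyloxy)-3-methoxybenzaldehyde
Product: 10 (S)-4-benzyl-3-{(2S,3E)-4-[4-(benzyloxy)-3-methoxyphenyl]-2-[(S)-[4-(benzyloxy)-3-methoxyphenyl](hydroxy)methyl]but-3-enoyl}oxazolidin-2-one, via boron Z-dienolate 8 (not isolated), via boron aldolate 9 (not isolated)
Conditions: Bu2BOTf, i-Pr2NEt, CH2Cl2, −78 → 0 °C; then 1, −78 → 0 °C; pH 7 buffer, MeOH, H2O2, 0 °C
Reagents that add atoms: none
Why: Evans syn-aldol reaction, in which the Z-boron dienolate reacts at its α-carbon through a closed Zimmerman–Traxler chair on the face away from the benzyl group of the (S)-auxiliary, so that the future C4 and the carbinol carbon are both set (2S and carbinol S in 10, the syn relationship and absolute sense of the target).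

**Step 4**
Reactants: 10 the syn-aldol adduct
Product: 11 (S)-4-benzyl-3-{(2S,3E)-4-[4-(benzyloxy)-3-methoxyphenyl]-2-[(S)-[4-(benzyloxy)-3-methoxyphenyl](tert-butyldimethylsilyloxy)methyl]but-3-enoyl}oxazolidin-2-one
Conditions: TBSOTf, 2,6-lutidine, CH2Cl2, −78 → 0 °C
Reagents that add atoms: tert-butyldimethylsilyl triflate, CC(C)(C)[Si](C)(C)OS(=O)(=O)C(F)(F)F
Why: Silylation of the secondary alcohol with the silyl triflate and a hindered pyridine base should block retro-aldol cleavage now and acyl migration later without touching a stereocentre.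

**Step 5**
Reactants: 11 the silylated imide
Product: 12 (2R,3E)-4-[4-(benzyloxy)-3-methoxyphenyl]-2-[(S)-[4-(benzyloxy)-3-methoxyphenyl](tert-butyldimethylsilyloxy)methyl]but-3-en-1-ol
Conditions: LiBH4, H2O (1 equiv), Et2O/THF, 0 °C
Reagents that add atoms: none
Why: Reductive cleavage of the N-acyl oxazolidinone with LiBH4 should reduce the activated exocyclic carbonyl to the primary alcohol without epimerising the adjacent centre (its descriptor changes to R only through priorities), and the auxiliary is recovered.

**Step 6**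
Reactants: 12 the primary alcohol
Product: 13 tert-butyl({(1S,2S,3E)-1,4-bis[4-(benzyloxy)-3-methoxyphenyl]-2-(chloromethyl)but-3-en-1-yl}oxy)dimethylsilane
Conditions: PPh3, CCl4, CH2Cl2, 0 → 40 °C
Reagents that add atoms: carbon tetrachloride, ClC(Cl)(Cl)Cl
Why: The Appel reaction should convert the primary alcohol into the chloride under neutral conditions with no free electrophilic chlorine to attack the electron-rich styrene; no stereocentre is touched.

**Step 7**
Reactants: 13 the styrenyl chloride
Product: 15 (4R)-3-[4-(benzyloxy)-3-methoxybenzyl]-4-[(S)-[4-(benzyloxy)-3-methoxyphenyl](tert-butyldimethylsilyloxy)methyl]dihydrofuran-2(3H)-one as a mixture of C3 epimers, via potassium chloro carboxylate 14 (not isolated)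
Conditions: HCO2K (5 equiv), 4CzIPN (2 mol %), 1-adamantanethiol (20 mol %), DMSO, blue LEDs (450 nm), 25 °C; then NaI (20 mol %), 70 °C, dark
Reagents that add atoms: potassium formate, [K+].[O-]C=O
Why: A thiyl radical abstracts hydrogen from formate to give CO2•−, which adds to the styrene β-carbon (the future C3) because only this regiochemistry leaves a benzylic radical beside the guaiacyl ring; the thiol returns a hydrogen atom to that radical to give carboxylate 14, and on warming its oxygen displaces the primary chloride at the future C5, so that the C2–C3 and O1–C5 bonds are made in one flask and the whole C2(=O)–O1 unit is the formate carbon with its two oxygens. The closest known reaction type is the photochemical anti-Markovnikov hydrocarboxylation of styrenes with formate salts (Giese-type addition of CO2•−), relayed here into the ordinary lactonisation of a γ-chloro carboxylate. The lactone, the only ring made in the route, closes by intramolecular SN2 displacement in the 5-exo-tet mode. The new stereocentre C3 arises from radical addition next to the C4 stereocentre with only weak acyclic (allylic strain) bias, so it is carried on as an epimer mixture and set thermodynamically in step 8, while no bond to C4 or to the carbinol carbon is made or broken, so both should keep their configuration. The step needs regioselectivity, secured by the aryl group on the distal alkene carbon, and chemoselectivity, secured by the choice of chloride (not reduced by CO2•− and slow to react with formate at 25 °C, unlike a bromide, iodide or sulfonate), by the hindered tertiary thiol (a poor SN2 nucleophile) and by the high effective molarity of five-ring closure over intermolecular attack of formate.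

**Step 8**
Reactants: 15 the lactone as C3 epimer mixture
Product: 16 (3R,4R)-3-[4-(benzyloxy)-3-methoxybenzyl]-4-[(S)-[4-(benzyloxy)-3-methoxyphenyl](tert-butyldimethylsilyloxy)methyl]dihydrofuran-2(3H)-one
Conditions: KOt-Bu (0.3 equiv), THF, −20 → 0 °C; AcOH quench
Reagents that add atoms: none
Why: Base-mediated epimerisation through the lactone enolate should drive the mixture to the 3,4-trans lactone, the more stable isomer with two bulky vicinal substituents, while C4 and the carbinol carbon are not acidic and the silyl ether prevents acyl migration.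

**Step 9**
Reactants: 16 the trans lactone
Product: 17 (3R,4R)-4-[(S)-(tert-butyldimethylsilyloxy)(4-hydroxy-3-methoxyphenyl)methyl]-3-(4-hydroxy-3-methoxybenzyl)dihydrofuran-2(3H)-one
Conditions: H2 (1 atm), Pd/C (10 wt % Pd), EtOAc, rt
Reagents that add atoms: none
Why: Catalytic hydrogenolysis of aryl benzyl ethers over Pd/C under neutral, low-pressure conditions should be much faster than cleavage of the hindered benzylic C–O bond, which the silyl group additionally shields.

**Step 10**
Reactants: 17 the bis-phenol silyl ether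
Product: 18 (3R,4R)-4-[(S)-hydroxy(4-hydroxy-3-methoxyphenyl)methyl]-3-(4-hydroxy-3-methoxybenzyl)dihydrofuran-2(3H)-one
Conditions: Bu4NF, AcOH (1:1), THF, 0 °C → rt
Reagents that add atoms: none
Why: Fluoride-mediated desilylation buffered with acetic acid should keep the phenols and the liberated benzylic alcohol protonated, so that neither quinone methide formation nor translactonisation is expected.

**Compound list**

1 | 4-(benzyloxy)-3-methoxybenzaldehyde | COc1cc(C=O)ccc1OCc1ccccc1 | starting material
2 | (2-carboxyethyl)triphenylphosphonium bromide | OC(=O)CC[P+](c1ccccc1)(c1ccccc1)c1ccccc1.[Br-] | starting material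
3 | sodium 3-(triphenylphosphoranylidene)propanoate | [Na+].[O-]C(=O)CC=P(c1ccccc1)(c1ccccc1)c1ccccc1 | intermediate
4 | (E)-4-[4-(benzyloxy)-3-methoxyphenyl]but-3-enoic acid | COc1cc(/C=C/CC(=O)O)ccc1OCc1ccccc1 | intermediate
5 | (S)-4-benzyloxazolidin-2-one | O=C1N[C@@H](Cc2ccccc2)CO1 | starting material
6 | (E)-4-[4-(benzyloxy)-3-methoxyphenyl]but-3-enoic pivalic anhydride | COc1cc(/C=C/CC(=O)OC(=O)C(C)(C)C)ccc1OCc1ccccc1 | intermediate
7 | (S)-4-benzyl-3-{(E)-4-[4-(benzyloxy)-3-methoxyphenyl]but-3-enoyl}oxazolidin-2-one | COc1cc(/C=C/CC(=O)N2[C@@H](Cc3ccccc3)COC2=O)ccc1OCc1ccccc1 | intermediate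
8 | dibutylboron Z-dienolate of 7 | CCCCB(CCCC)O/C(N1[C@@H](Cc2ccccc2)COC1=O)=C\C=C\c1ccc(OCc2ccccc2)c(OC)c1 | intermediate
9 | dibutylboron aldolate of 10 | O=C(N1[C@@H](Cc2ccccc2)COC1=O)[C@@H](/C=C/c1ccc(OCc2ccccc2)c(OC)c1)[C@H](OB(CCCC)CCCC)c1ccc(OCc2ccccc2)c(OC)c1 | intermediate
10 | (S)-4-benzyl-3-{(2S,3E)-4-[4-(benzyloxy)-3-methoxyphenyl]-2-[(S)-[4-(benzyloxy)-3-methoxyphenyl](hydroxy)methyl]but-3-enoyl}oxazolidin-2-one | O=C(N1[C@@H](Cc2ccccc2)COC1=O)[C@@H](/C=C/c1ccc(OCc2ccccc2)c(OC)c1)[C@H](O)c1ccc(OCc2ccccc2)c(OC)c1 | intermediate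
11 | tert-butyldimethylsilyl ether of 10 | O=C(N1[C@@H](Cc2ccccc2)COC1=O)[C@@H](/C=C/c1ccc(OCc2ccccc2)c(OC)c1)[C@H](O[Si](C)(C)C(C)(C)C)c1ccc(OCc2ccccc2)c(OC)c1 | intermediate
12 | (2R,3E)-4-[4-(benzyloxy)-3-methoxyphenyl]-2-[(S)-[4-(benzyloxy)-3-methoxyphenyl](tert-butyldimethylsilyloxy)methyl]but-3-en-1-ol | OC[C@@H](/C=C/c1ccc(OCc2ccccc2)c(OC)c1)[C@H](O[Si](C)(C)C(C)(C)C)c1ccc(OCc2ccccc2)c(OC)c1 | intermediate
13 | tert-butyl({(1S,2S,3E)-1,4-bis[4-(benzyloxy)-3-methoxyphenyl]-2-(chloromethyl)but-3-en-1-yl}oxy)dimethylsilane | ClC[C@@H](/C=C/c1ccc(OCc2ccccc2)c(OC)c1)[C@H](O[Si](C)(C)C(C)(C)C)c1ccc(OCc2ccccc2)c(OC)c1 | intermediate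
14 | potassium (3S,4S)-2-[4-(benzyloxy)-3-methoxybenzyl]-4-[4-(benzyloxy)-3-methoxyphenyl]-4-(tert-butyldimethylsilyloxy)-3-(chloromethyl)butanoate, both C2 epimers | [K+].[O-]C(=O)C(Cc1ccc(OCc2ccccc2)c(OC)c1)[C@H](CCl)[C@H](O[Si](C)(C)C(C)(C)C)c1ccc(OCc2ccccc2)c(OC)c1 | intermediate
15 | (4R)-3-[4-(benzyloxy)-3-methoxybenzyl]-4-[(S)-[4-(benzyloxy)-3-methoxyphenyl](tert-butyldimethylsilyloxy)methyl]dihydrofuran-2(3H)-one, C3 epimer mixture | COc1cc(CC2C(=O)OC[C@@H]2[C@H](O[Si](C)(C)C(C)(C)C)c2ccc(OCc3ccccc3)c(OC)c2)ccc1OCc1ccccc1 | intermediate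
16 | (3R,4R)-3-[4-(benzyloxy)-3-methoxybenzyl]-4-[(S)-[4-(benzyloxy)-3-methoxyphenyl](tert-butyldimethylsilyloxy)methyl]dihydrofuran-2(3H)-one | COc1cc(C[C@H]2C(=O)OC[C@@H]2[C@H](O[Si](C)(C)C(C)(C)C)c2ccc(OCc3ccccc3)c(OC)c2)ccc1OCc1ccccc1 | intermediate
17 | (3R,4R)-4-[(S)-(tert-butyldimethylsilyloxy)(4-hydroxy-3-methoxyphenyl)methyl]-3-(4-hydroxy-3-methoxybenzyl)dihydrofuran-2(3H)-one | COc1cc(C[C@H]2C(=O)OC[C@@H]2[C@H](O[Si](C)(C)C(C)(C)C)c2ccc(O)c(OC)c2)ccc1O | intermediate
18 | (3R,4R)-4-[(S)-hydroxy(4-hydroxy-3-methoxyphenyl)methyl]-3-(4-hydroxy-3-methoxybenzyl)dihydrofuran-2(3H)-one | COc1cc(C[C@H]2C(=O)OC[C@@H]2[C@H](O)c2ccc(O)c(OC)c2)ccc1O | target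

**Step count and risks**

Total steps: 10. Longest linear sequence: 10 steps (1 → 18); aldehyde 1 enters twice and auxiliary 5 once.

Steps most likely to fail:

Step 7. What may go wrong: slow addition of the nucleophilic CO2•− to an electron-rich, β-branched styrene; reversible hydrogen abstraction by the thiyl radical at the allylic C–H of the future C4 or at the carbinol C–H, eroding configuration; substitution of the chloride by formate or thiolate before carboxylation; incomplete ring closure. Fallback: set out from alcohol 12 and build the lactone by alkoxycarbonyl radical cyclisation. Acylation of 12 with Se-phenyl carbonochloridoselenoate and pyridine in CH2Cl2 at 0 °C should give O-{(2R,3E)-4-[4-(benzyloxy)-3-methoxyphenyl]-2-[(S)-[4-(benzyloxy)-3-methoxyphenyl](tert-butyldimethylsilyloxy)methyl]but-3-en-1-yl} Se-phenyl carbonoselenoate F1. Slow addition of Bu3SnH and AIBN in benzene at 80 °C should then release the alkoxycarbonyl radical, which cyclises 5-exo-trig onto the styrene β-carbon and is reduced at the benzylic position, returning to the route at lactone 15.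

Step 3. What may go wrong: loss of α-regiocontrol of the aryl-terminated dienolate (γ-attack), sluggish addition to the electron-rich aldehyde, or retro-aldol cleavage of the electron-rich benzylic aldolate during work-up. Fallback: set out from auxiliary 5 and aldehyde 1 and use the precedented deconjugative crotonyl aldol, adding the aryl ring afterwards. Acylation of 5 (n-BuLi, crotonyl chloride, THF, −78 °C) should give (S)-4-benzyl-3-[(E)-but-2-enoyl]oxazolidin-2-one F2. Bu2BOTf/Et3N should convert it into the dibutylboron dienolate F3, which adds 1 at its α-carbon to give the boron aldolate F4 and, after oxidative work-up, (S)-4-benzyl-3-{(2S)-2-[(S)-[4-(benzyloxy)-3-methoxyphenyl](hydroxy)methyl]but-3-enoyl}oxazolidin-2-one F5. TBSOTf/2,6-lutidine should give its tert-butyldimethylsilyl ether F6. Cross-metathesis of F6 with 1-(benzyloxy)-2-methoxy-4-vinylbenzene F7 (from 1 with Ph3PCH3Br and KOt-Bu), using second-generation Grubbs catalyst in CH2Cl2 at 40 °C, should return to the route at silylated imide 11.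

Step 10. What may go wrong: slow fluoride attack at the hindered benzylic silyl ether, forcing conditions under which phenoxide-assisted loss of the benzylic oxygen (quinone methide formation) or acyl migration to the liberated secondary alkoxide can begin. Fallback: set out from 16 and invert the order of unveiling, so that fluoride never meets a free phenol. Bu4NF/AcOH in THF should give (3R,4R)-3-[4-(benzyloxy)-3-methoxybenzyl]-4-[(S)-[4-(benzyloxy)-3-methoxyphenyl](hydroxy)methyl]dihydrofuran-2(3H)-one F8. Brief hydrogenolysis (H2 at 1 atm, Pd/C, EtOAc, rt, stopped when the benzyl ethers are consumed) should then return to the route at target 18, since O-debenzylation is expected to be much faster than hydrogenolysis of the secondary benzylic alcohol.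

**Further compounds**

F1 | step 7 | O-{(2R,3E)-4-[4-(benzyloxy)-3-methoxyphenyl]-2-[(S)-[4-(benzyloxy)-3-methoxyphenyl](tert-butyldimethylsilyloxy)methyl]but-3-en-1-yl} Se-phenyl carbonoselenoate | O=C([Se]c1ccccc1)OC[C@@H](/C=C/c1ccc(OCc2ccccc2)c(OC)c1)[C@H](O[Si](C)(C)C(C)(C)C)c1ccc(OCc2ccccc2)c(OC)c1
F2 | step 3 | (S)-4-benzyl-3-[(E)-but-2-enoyl]oxazolidin-2-one | C/C=C/C(=O)N1[C@@H](Cc2ccccc2)COC1=O
F3 | step 3 | dibutylboron Z-dienolate of F2 | CCCCB(CCCC)O/C(N1[C@@H](Cc2ccccc2)COC1=O)=C\C=C
F4 | step 3 | dibutylboron aldolate of F5 | O=C(N1[C@@H](Cc2ccccc2)COC1=O)[C@@H](C=C)[C@H](OB(CCCC)CCCC)c1ccc(OCc2ccccc2)c(OC)c1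
F5 | step 3 | (S)-4-benzyl-3-{(2S)-2-[(S)-[4-(benzyloxy)-3-methoxyphenyl](hydroxy)methyl]but-3-enoyl}oxazolidin-2-one | O=C(N1[C@@H](Cc2ccccc2)COC1=O)[C@@H](C=C)[C@H](O)c1ccc(OCc2ccccc2)c(OC)c1
F6 | step 3 | tert-butyldimethylsilyl ether of F5 | O=C(N1[C@@H](Cc2ccccc2)COC1=O)[C@@H](C=C)[C@H](O[Si](C)(C)C(C)(C)C)c1ccc(OCc2ccccc2)c(OC)c1
F7 | step 3 | 1-(benzyloxy)-2-methoxy-4-vinylbenzene | C=Cc1ccc(OCc2ccccc2)c(OC)c1
F8 | step 10 | (3R,4R)-3-[4-(benzyloxy)-3-methoxybenzyl]-4-[(S)-[4-(benzyloxy)-3-methoxyphenyl](hydroxy)methyl]dihydrofuran-2(3H)-one | COc1cc(C[C@H]2C(=O)OC[C@@H]2[C@H](O)c2ccc(OCc3ccccc3)c(OC)c2)ccc1OCc1ccccc1
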